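**Retrosynthetic overview**
1. Ring A is closed last: target ⇐ ring closure and acetylation of a 1,5-dialdehyde ⇐ glycol cleavage of a cyclopentane cis-diol carried as its acetonide.
2. Ring B: the δ-lactone ⇐ Baeyer–Villiger ring expansion of a cis-bicyclo[3.3.0]octan-3-one (key step; the lactone C–O bond arises by a 1,2-shift with retention).
3. That ketone ⇐ bicyclic enone by conjugate reduction and enolate hydroxyprenylation with isoprene monoxide (convex-face control).
4. Enone ⇐ Wacker/aldol annulation ⇐ three-component coupling of the ribose-derived acetonide enone, an alkenyl Grignard reagent and allyl iodide.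
5. Ring order: cyclopentane (bought) → second carbocycle (step 4) → ring B by ring expansion (step 6) → ring A (step 8).

Labels for the target atoms: C-a = CH bearing the alkenyl chain; C-b = acetal CH(OAc); C-c = enol-ether CH; C-d = its alkene partner at the ring fusion; C-e = lactone O–CH; C-f = lactone C=O; C-g = CH2; C-h = sp3 ring-fusion CH. Target configuration: C-a R, C-b R, C-e S, C-h S, side-chain alkene E.
Assumption: enone 5 and bromo ketal 1 are bought as catalogue compounds. In 8–17 the α face is the face of the two ring oxygens from 5 and the β face is the opposite one.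
Bicyclo[3.3.0]octane numbering used for 11, 12, 14, 15: C1 = C-d, C2 = C-e, C3 = C-f, C4 = C-g, C5 = C-h, C6 = C-a, C7 = C-b, C8 = C-c.

**Step 1**
Reactants: 1 2-(2-bromoethyl)-2-methyl-1,3-dioxolane; 2 2,3-dibromoprop-1-ene
Product: 4 2-(4-bromopent-4-en-1-yl)-2-methyl-1,3-dioxolane, via Grignard reagent 3 (not isolated)
Conditions: Mg, THF, 25 °C; then 2, CuI (5 mol%), 0 °C → rt
Reagents that add atoms: none
Why: Magnesium insertion gives the primary Grignard reagent, which displaces the allylic bromide of 2 in a copper-catalysed SN2/SN2' allylic substitution (both modes give the same 2-bromoalkene) while the vinylic bromide stays; no stereocentre is formed.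

**Step 2**
Reactants: 4 2-(4-bromopent-4-en-1-yl)-2-methyl-1,3-dioxolane; 5 (3aR,6aR)-2,2-dimethyl-3a,6a-dihydro-4H-cyclopenta[d][1,3]dioxol-4-one; 6 3-iodoprop-1-ene
Product: 9 (3aR,5S,6R,6aR)-5-allyl-2,2-dimethyl-6-[5-(2-methyl-1,3-dioxolan-2-yl)pent-1-en-2-yl]tetrahydro-4H-cyclopenta[d][1,3]dioxol-4-one, via alkenyl Grignard reagent 7 (not isolated), via magnesium enolate 8 (not isolated)
Conditions: Mg, THF, 50 °C; then CuBr·SMe2 (15 mol%), 5, THF, −78 °C; then 6, DMPU, −78 → −20 °C
Reagents that add atoms: none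
Why: Copper-catalysed conjugate addition with enolate alkylation (three-component coupling): the alkenyl group adds anti to the dioxolane and sets C-a, and the regiodefined magnesium enolate is C-allylated anti to the new alkenyl group, which sets C-h with its hydrogen cis to the alkenyl chain.

**Step 3**
Reactants: 9 allyl ketone
Product: 10 (3aR,5S,6R,6aR)-2,2-dimethyl-6-[5-(2-methyl-1,3-dioxolan-2-yl)pent-1-en-2-yl]-5-(2-oxopropyl)tetrahydro-4H-cyclopenta[d][1,3]dioxol-4-one
Conditions: PdCl2 (10 mol%), CuCl, O2 (1 atm), DMF/H2O 7:1, rt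
Reagents that add atoms: water, O
Why: Wacker oxidation turns the monosubstituted allyl alkene into the methyl ketone with Markovnikov selectivity, the 1,1-disubstituted alkene being a poor substrate; no stereocentre changes.

**Step 4**
Reactants: 10 1,4-diketone
Product: 12 7,8-(isopropylidenedioxy)-6-[5-(2-methyl-1,3-dioxolan-2-yl)pent-1-en-2-yl]bicyclo[3.3.0]oct-1-en-3-one (H-5 and 6-alkenyl β; both oxygens α), via aldol adduct 11 (not isolated)
Conditions: KOt-Bu (0.5 equiv), t-BuOH/THF, 0 °C → rt
Reagents that add atoms: none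
Why: Intramolecular aldol condensation: the unhindered methyl-ketone enolate adds 5-exo to the ring ketone from the face of its own tether (cis ring fusion) and E1cB loss of water gives the conjugated enone; base is kept substoichiometric and cold because the α,β-dialkoxy ketone can lose the acetonide oxygen by β-elimination.

**Step 5**
Reactants: 12 bicyclic enone; 13 2-methyl-2-vinyloxirane
Product: 15 2-[(E)-4-(dimethylphenylsilyloxy)-3-methylbut-2-en-1-yl]-7,8-(isopropylidenedioxy)-6-[5-(2-methyl-1,3-dioxolan-2-yl)pent-1-en-2-yl]-cis-bicyclo[3.3.0]octan-3-one (H-1; H-5; C2 chain; C6 alkenyl all β), via silyl enol ether 14 (not isolated)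
Conditions: Cu(OAc)2·H2O (5 mol%), 1,2-bis(diphenylphosphino)benzene (5 mol%), PhMe2SiH (1.1 equiv), toluene, 0 °C; then 13 (1.3 equiv), Pd2(dba)3 (2.5 mol%), dppe (6 mol%), THF, 0 °C → rt
Reagents that add atoms: dimethylphenylsilane, C[SiH](C)c1ccccc1
Why: Proposed new method: reductive Tsuji–Trost hydroxyprenylation, in which a phosphine-ligated copper hydride adds 1,4 to the β,β-disubstituted enone on the convex face (cis to H at C-h, anti to the oxygen on C-c; sets C-d) and σ-bond metathesis with the silane gives silyl enol ether 14, zerovalent palladium then opens isoprene monoxide to a zwitterionic π-allyl alkoxide whose alkoxide takes the silyl group from 14, and the freed enolate attacks the unsubstituted allyl terminus on its convex face (sets C-e, chain cis to the ring-fusion hydrogens) through the syn π-allyl complex (E alkene); the closest known reactions are the alkoxide-triggered Tsuji–Trost allylation of silyl enol ethers by allyl carbonates, the palladium-catalysed 1,4-addition of soft carbon nucleophiles to vinyl epoxides and copper-hydride conjugate reduction with enolate trapping.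

**Step 6**
Reactants: 15 bicyclic ketone
Product: 16 1-[(E)-4-(dimethylphenylsilyloxy)-3-methylbut-2-en-1-yl]-6,7-(isopropylidenedioxy)-5-[5-(2-methyl-1,3-dioxolan-2-yl)pent-1-en-2-yl]hexahydrocyclopenta[c]pyran-3(1H)-one
Conditions: Me3SiOOSiMe3 (2.5 equiv), SnCl4 (20 mol%), trans-cyclohexane-1,2-diamine (20 mol%), 4 Å MS, CH2Cl2, −20 → 0 °C
Reagents that add atoms: bis(trimethylsilyl) peroxide, C[Si](C)(C)OO[Si](C)(C)C
Why: Baeyer–Villiger ring expansion (1,2-shift of carbon to oxygen in the Criegee adduct): the more substituted α-carbon C-e migrates with retention, so its bond to the carbonyl becomes the C–O bond of the δ-lactone (ring B) with the configuration set in step 5, and the Lewis-acid-activated silyl peroxide oxidises the ketone without epoxidising the two C=C bonds.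

**Step 7**
Reactants: 16 δ-lactone
Product: 18 6-[(E)-4-hydroxy-3-methylbut-2-en-1-yl]-4-(3-methylidene-1,7-dioxooctan-2-yl)-2-oxooxane-5-carbaldehyde, via triol 17 (not isolated)
Conditions: H5IO6 (3 equiv), THF/H2O 3:1, 0 °C → rt
Reagents that add atoms: water, O
Why: Periodic acid acts as acid and oxidant: hydrolysis of acetonide, dioxolane and silyl ether is followed by Malaprade glycol cleavage of the cis-diol, which is far faster than any alkene oxidation, to give the 1,5-dialdehyde; no stereocentre is touched (the one at C-d becomes irrelevant in step 8).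

**Step 8**
Reactants: 18 dialdehyde
Product: 20 target CNP0120157.1, via lactol 19 (not isolated)
Conditions: Ac2O (4 equiv), pyridine, DMAP (5 mol%), CH2Cl2, 0 °C
Reagents that add atoms: acetic anhydride, CC(=O)OC(C)=O
Why: Ring–chain tautomerism of the 1,5-dialdehyde (enol oxygen of the C-d aldehyde adds to the C-b aldehyde, as in iridoid lactols) closes ring A, and O-acetylation of the lactol and of the primary allylic alcohol traps it; the acetoxy group is expected axial and trans to the alkenyl group at C-a (anomeric effect), which sets C-b.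

**Compound list**
1 | 2-(2-bromoethyl)-2-methyl-1,3-dioxolane | CC1(CCBr)OCCO1 | starting material
2 | 2,3-dibromoprop-1-ene | C=C(Br)CBr | starting material
3 | [2-(2-methyl-1,3-dioxolan-2-yl)ethyl]magnesium bromide | CC1(CC[Mg]Br)OCCO1 | intermediate
4 | 2-(4-bromopent-4-en-1-yl)-2-methyl-1,3-dioxolane | CC1(CCCC(Br)=C)OCCO1 | intermediate
5 | (3aR,6aR)-2,2-dimethyl-3a,6a-dihydro-4H-cyclopenta[d][1,3]dioxol-4-one | CC1(C)O[C@@H]2C=CC(=O)[C@@H]2O1 | starting material
6 | 3-iodoprop-1-ene (allyl iodide) | C=CCI | starting material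
7 | [5-(2-methyl-1,3-dioxolan-2-yl)pent-1-en-2-yl]magnesium bromide | CC1(CCCC(=C)[Mg]Br)OCCO1 | intermediate
8 | bromomagnesium (3aR,6R,6aR)-2,2-dimethyl-6-[5-(2-methyl-1,3-dioxolan-2-yl)pent-1-en-2-yl]-6,6a-dihydro-3aH-cyclopenta[d][1,3]dioxol-4-olate (alkenyl β) | CC1(C)O[C@@H]2[C@@H](C(=C)CCCC3(C)OCCO3)C=C(O[Mg]Br)[C@@H]2O1 | intermediate
9 | (3aR,5S,6R,6aR)-5-allyl-2,2-dimethyl-6-[5-(2-methyl-1,3-dioxolan-2-yl)pent-1-en-2-yl]tetrahydro-4H-cyclopenta[d][1,3]dioxol-4-one (alkenyl β, allyl α) | CC1(C)O[C@@H]2[C@@H](C(=C)CCCC3(C)OCCO3)[C@H](CC=C)C(=O)[C@@H]2O1 | intermediate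
10 | (3aR,5S,6R,6aR)-2,2-dimethyl-6-[5-(2-methyl-1,3-dioxolan-2-yl)pent-1-en-2-yl]-5-(2-oxopropyl)tetrahydro-4H-cyclopenta[d][1,3]dioxol-4-one | CC1(C)O[C@@H]2[C@@H](C(=C)CCCC3(C)OCCO3)[C@H](CC(C)=O)C(=O)[C@@H]2O1 | intermediate
11 | 1-hydroxy-7,8-(isopropylidenedioxy)-6-[5-(2-methyl-1,3-dioxolan-2-yl)pent-1-en-2-yl]-cis-bicyclo[3.3.0]octan-3-one (OH-1, H-5 and 6-alkenyl β; oxygens at C7, C8 α) | CC1(C)O[C@@H]2[C@@H](C(=C)CCCC3(C)OCCO3)[C@@H]4CC(=O)C[C@]4(O)[C@@H]2O1 | intermediate
12 | 7,8-(isopropylidenedioxy)-6-[5-(2-methyl-1,3-dioxolan-2-yl)pent-1-en-2-yl]bicyclo[3.3.0]oct-1-en-3-one (H-5 and 6-alkenyl β; oxygens α) | CC1(C)O[C@@H]2[C@@H](C(=C)CCCC3(C)OCCO3)[C@@H]4CC(=O)C=C4[C@@H]2O1 | intermediate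
13 | 2-methyl-2-vinyloxirane (isoprene monoxide, racemic) | C=CC1(C)CO1 | starting material
14 | 3-(dimethylphenylsilyloxy)-7,8-(isopropylidenedioxy)-6-[5-(2-methyl-1,3-dioxolan-2-yl)pent-1-en-2-yl]-cis-bicyclo[3.3.0]oct-2-ene (H-1, H-5 and 6-alkenyl β) | CC1(C)O[C@@H]2[C@@H](C(=C)CCCC3(C)OCCO3)[C@@H]4CC(O[Si](C)(C)c5ccccc5)=C[C@@H]4[C@@H]2O1 | intermediate
15 | 2-[(E)-4-(dimethylphenylsilyloxy)-3-methylbut-2-en-1-yl]-7,8-(isopropylidenedioxy)-6-[5-(2-methyl-1,3-dioxolan-2-yl)pent-1-en-2-yl]-cis-bicyclo[3.3.0]octan-3-one (H-1, H-5, C2 chain and C6 alkenyl β; acetonide α) | CC1(C)O[C@@H]2[C@@H](C(=C)CCCC3(C)OCCO3)[C@@H]4CC(=O)[C@@H](C/C=C(\C)CO[Si](C)(C)c5ccccc5)[C@@H]4[C@@H]2O1 | intermediate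
16 | 1-[(E)-4-(dimethylphenylsilyloxy)-3-methylbut-2-en-1-yl]-6,7-(isopropylidenedioxy)-5-[5-(2-methyl-1,3-dioxolan-2-yl)pent-1-en-2-yl]hexahydrocyclopenta[c]pyran-3(1H)-one (C1 chain, H-4a, H-7a and 5-alkenyl β; acetonide α) | CC1(C)O[C@@H]2[C@@H](C(=C)CCCC3(C)OCCO3)[C@@H]4CC(=O)O[C@@H](C/C=C(\C)CO[Si](C)(C)c5ccccc5)[C@@H]4[C@@H]2O1 | intermediate
17 | 6,7-dihydroxy-1-[(E)-4-hydroxy-3-methylbut-2-en-1-yl]-5-(6-oxohept-1-en-2-yl)hexahydrocyclopenta[c]pyran-3(1H)-one (configuration as in 16) | O[C@@H]1[C@@H](C(=C)CCCC(C)=O)[C@@H]2CC(=O)O[C@@H](C/C=C(\C)CO)[C@@H]2[C@@H]1O | intermediate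
18 | 6-[(E)-4-hydroxy-3-methylbut-2-en-1-yl]-4-(3-methylidene-1,7-dioxooctan-2-yl)-2-oxooxane-5-carbaldehyde (configuration at C-a, C-d, C-e, C-h as in 16) | O=C[C@@H](C(=C)CCCC(C)=O)[C@@H]1CC(=O)O[C@@H](C/C=C(\C)CO)[C@@H]1C=O | intermediate
19 | lactol: the target with OH in place of both acetoxy groups (C-a R, C-e S, C-h S; lactol OH trans to the alkenyl group) | C=C(CCCC(C)=O)[C@@H]1[C@@H](O)OC=C2[C@H](C/C=C(\C)CO)OC(=O)C[C@H]21 | intermediate
20 | CNP0120157.1: bicyclic δ-lactone/2-acetoxydihydropyran with (E)-4-acetoxy-3-methylbut-2-enyl at C-e and 6-oxohept-1-en-2-yl at C-a (C-a R, C-b R, C-e S, C-h S) | C=C(CCCC(C)=O)[C@@H]1[C@@H](OC(C)=O)OC=C2[C@H](C/C=C(\C)COC(C)=O)OC(=O)C[C@H]21 | target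

**Step count and risks**
Total steps: 8. Longest linear sequence: 8 (1 → 4 → 9 → 10 → 12 → 15 → 16 → 18 → 20).

The three steps most likely to fail:

Step 4 (aldol condensation). The α,β-dialkoxy ketone 10 and the γ-alkoxy enone 12 can lose the acetonide oxygen by β-elimination under alkoxide base. The fallback separates addition and dehydration and sets out from diketone 10. Cy2BCl/Et3N (Et2O, −78 °C) enolises only the methyl terminus to the dicyclohexylboron enolate F1, which adds to the ring ketone to give the boron aldolate F2. Work-up with MeOH and pH 7 buffer releases aldol adduct 11, which is isolated this time. MsCl/Et3N/DMAP (CH2Cl2, 0 °C) converts it into the tertiary mesylate F3, which loses methanesulfonic acid on addition of DBU and comes back to the route at enone 12.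

Step 5 (proposed new reductive hydroxyprenylation). Risks are reduction of the π-allyl complex by residual hydride, 1,2- instead of 1,4-opening of the epoxide, and a modest E/Z ratio. The fallback uses known chemistry and sets out from enone 12. The copper-hydride reduction with PhMe2SiH is stopped at silyl enol ether 14, which is isolated. The electrophile is made from 13: TiCl4 (CH2Cl2, −80 °C) opens it to (E)-4-chloro-2-methylbut-2-en-1-ol F4, and PhMe2SiCl/imidazole gives its dimethylphenylsilyl ether F5. MeLi (THF, 0 °C) cleaves 14 to the lithium enolate F6, which is alkylated on its convex face by F5 (NaI, DMPU, −78 → 0 °C) and comes back to the route at ketone 15.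

Step 6 (Baeyer–Villiger ring expansion). The Lewis acid may open the acetonide or the dioxolane, and any peracid-type pathway would epoxidise the trisubstituted alkene. The fallback sets out from ketone 15 and replaces the electrophilic silyl peroxide by a biocatalytic oxidation with a cyclopentanone or cyclohexanone monooxygenase (whole cells, air, glucose for cofactor recycling, pH 7.5, 25 °C). The enzyme-bound flavin hydroperoxide is nucleophilic, adds only to the ketone and leaves alkenes, acetals and the silyl ether alone. It comes back to the route at lactone 16 and makes no new compound.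

**Further compounds**
F1 | step 4 | dicyclohexylboron enolate of 10 at the methyl terminus | CC1(C)O[C@@H]2[C@@H](C(=C)CCCC3(C)OCCO3)[C@H](CC(=C)OB(C4CCCCC4)C4CCCCC4)C(=O)[C@@H]2O1
F2 | step 4 | dicyclohexylboron aldolate of 11 | CC1(C)O[C@@H]2[C@@H](C(=C)CCCC3(C)OCCO3)[C@@H]4CC(=O)C[C@]4(OB(C5CCCCC5)C5CCCCC5)[C@@H]2O1
F3 | step 4 | tertiary mesylate of 11 | CC1(C)O[C@@H]2[C@@H](C(=C)CCCC3(C)OCCO3)[C@@H]4CC(=O)C[C@]4(OS(C)(=O)=O)[C@@H]2O1
F4 | step 5 | (E)-4-chloro-2-methylbut-2-en-1-ol | ClC/C=C(\C)CO
F5 | step 5 | (E)-[(4-chloro-2-methylbut-2-en-1-yl)oxy]dimethyl(phenyl)silane | ClC/C=C(\C)CO[Si](C)(C)c1ccccc1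
F6 | step 5 | lithium enolate corresponding to 14 | CC1(C)O[C@@H]2[C@@H](C(=C)CCCC3(C)OCCO3)[C@@H]4CC(O[Li])=C[C@@H]4[C@@H]2O1
F0 | step 6 | none | none
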